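Ring A is treated as an aromatised 4-aroyl-5-ethylcyclohexane-1,3-dione. Its C4 and C6 hydroxyls are the two dione carbonyls, so the congested junction of C1 (acyl) and C2 (ethyl) is assembled while both carbons are still tetrahedral. In one operation the central carbon of a ring B aroylacetone adds to ethyl (E)-pent-2-enoate (C1–C2) and the acetyl methyl carbon then closes onto the ester (C5–C4). This delivers all of ring A with the diaryl ketone already installed. The precursor is a 1-arylbutane-1,3-dione whose aryl group is ring B as its dimethyl ether, bearing the future pyranone arm as a benzyl-protected 2-hydroxyethyl chain.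

Key step: step 5

Remark: the target is achiral, so the racemic trans dione of step 5 needs no stereocontrol; both of its stereocentres vanish in step 6.

Step 1
Reactants: 1 2-(3,5-dimethoxyphenyl)acetic acid
Product: 2 2-(3,5-dimethoxyphenyl)ethan-1-ol
Conditions: BH3·SMe2, THF, 0 °C to rt; then MeOH, H2O
Reagents that add atoms: none
Why: Borane reduction of a carboxylic acid proceeds through an acyloxyborane to the primary alcohol and leaves the aryl methyl ethers untouched.

Step 2
Reactants: 2 2-(3,5-dimethoxyphenyl)ethan-1-ol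
Product: 3 1-[2-(benzyloxy)ethyl]-3,5-dimethoxybenzene
Conditions: NaH, BnBr, Bu4NI (cat.), THF, 0 °C to rt
Reagents that add atoms: benzyl bromide, BrCc1ccccc1
Why: Williamson etherification of the primary sodium alkoxide should be clean because the substrate has no other acidic or electrophilic site.

Step 3
Reactants: 3 1-[2-(benzyloxy)ethyl]-3,5-dimethoxybenzene; 4 acetic acid
Product: 6 1-{2-[2-(benzyloxy)ethyl]-4,6-dimethoxyphenyl}ethan-1-one, via acetyl trifluoroacetate 5 (not isolated)
Conditions: AcOH, (CF3CO)2O, CH2Cl2, 0 °C; then 3, 0 °C to rt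
Reagents that add atoms: none
Why: Friedel–Crafts acylation by the mixed anhydride should occur at the ring position beside the side chain (para to one methoxy group, ortho to the other, and less shielded than the position between the two methoxy groups), and the metal-free acidic medium should leave the benzyl ether intact.

Step 4
Reactants: 6 1-{2-[2-(benzyloxy)ethyl]-4,6-dimethoxyphenyl}ethan-1-one; 7 ethyl acetate
Product: 8 1-{2-[2-(benzyloxy)ethyl]-4,6-dimethoxyphenyl}butane-1,3-dione
Conditions: NaH, EtOAc (excess), THF, reflux; then 1 M HCl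
Reagents that add atoms: none
Why: In this crossed Claisen condensation the sodium enolate of the methyl ketone is acylated by ethyl acetate, and deprotonation of the 1,3-diketone formed pulls the equilibrium over; the reaction type tolerates two ortho substituents on the aryl ketone.

Step 5
Reactants: 8 1-{2-[2-(benzyloxy)ethyl]-4,6-dimethoxyphenyl}butane-1,3-dione; 9 ethyl (E)-pent-2-enoate
Product: 11 rac-(4S,5R)-4-{2-[2-(benzyloxy)ethyl]-4,6-dimethoxybenzoyl}-5-ethylcyclohexane-1,3-dione (racemic trans isomer), via open-chain Michael adduct 10 (not isolated)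
Conditions: NaOEt (2.2 equiv), 9 (1.5 equiv), EtOH, reflux; then 1 M HCl, 0 °C
Reagents that add atoms: none
Why: Ethoxide converts 8 into its stabilised enolate, whose central carbon adds in a conjugate (Michael) sense to the β-carbon of 9 to give 10 (ring A C1–C2), and reversible deprotonation of the acetyl methyl group of 10 then allows a Claisen attack on the ester with loss of ethoxide (ring A C5–C4). The closest known reaction type is the alkoxide-mediated Michael–Claisen annulation of 1,3-dicarbonyl compounds with crotonate-type esters that gives dihydroresorcinols. The six-membered ring closes in a 6-(enolendo)-exo-trig mode. The two new stereocentres, dione carbons C4 and C5, form without external control; C4 lies between two carbonyl groups and equilibrates, so the trans isomer with both substituents equatorial should dominate, and both centres are erased in step 6. The step needs C- and not O-alkylation in the Michael addition and ring closure through the methyl carbon only: the soft delocalised enolate under equilibrating conditions favours C-alkylation, the methyl carbon is the only enolisable position that reaches the ester through a six-membered transition state, and the aryl ketone, twisted and shielded by its two ortho substituents, stays a spectator. Reversible side paths (retro-Michael, O-acylation) should drain into the acidic dione enolate of 11, whose formation is effectively irreversible.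

Step 6
Reactants: 11 rac-(4S,5R)-4-{2-[2-(benzyloxy)ethyl]-4,6-dimethoxybenzoyl}-5-ethylcyclohexane-1,3-dione
Product: 12 {2-[2-(benzyloxy)ethyl]-4,6-dimethoxyphenyl}(2-ethyl-6-hydroxy-4-methoxyphenyl)methanone
Conditions: I2 (2 equiv), MeOH, reflux
Reagents that add atoms: methanol, CO
Why: In this iodine–methanol oxidative aromatisation the dione carbonyl remote from the aroyl group is expected to form its vinylogous methyl ester, iodination next to the remaining carbonyl and loss of HI supply the missing double bond, and tautomerisation gives the arene with the hydrogen-bonded hydroxyl beside the ketone left free.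

Step 7
Reactants: 12 {2-[2-(benzyloxy)ethyl]-4,6-dimethoxyphenyl}(2-ethyl-6-hydroxy-4-methoxyphenyl)methanone
Product: 13 {2-[2-(benzyloxy)ethyl]-4,6-dimethoxyphenyl}(2-ethyl-4,6-dimethoxyphenyl)methanone
Conditions: MeI, K2CO3, DMF, 50 °C
Reagents that add atoms: iodomethane, CI
Why: Williamson O-methylation of the remaining chelated phenol gives the uniformly methyl-protected benzophenone, and any dimethyl ether or free resorcinol carried over from step 6 converges on the same compound.

Step 8
Reactants: 13 {2-[2-(benzyloxy)ethyl]-4,6-dimethoxyphenyl}(2-ethyl-4,6-dimethoxyphenyl)methanone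
Product: 14 (2-ethyl-4,6-dimethoxyphenyl)[2-(2-hydroxyethyl)-4,6-dimethoxyphenyl]methanone
Conditions: H2 (1 atm), 10% Pd/C, EtOAc, rt
Reagents that add atoms: none
Why: Palladium-catalysed hydrogenolysis cleaves the benzylic C–O bond of the benzyl ether selectively, since aryl methyl ethers are inert and the electron-rich diaryl ketone flanked by four ortho substituents should resist reduction.

Step 9
Reactants: 14 (2-ethyl-4,6-dimethoxyphenyl)[2-(2-hydroxyethyl)-4,6-dimethoxyphenyl]methanone
Product: 15 2-[2-(2-ethyl-4,6-dimethoxybenzoyl)-3,5-dimethoxyphenyl]acetic acid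
Conditions: TEMPO (cat.), NaClO2, NaOCl (cat.), MeCN/aq. NaH2PO4–Na2HPO4 buffer (pH 6.7), 35 °C
Reagents that add atoms: sodium chlorite, [Na+].[O-]Cl=O
Why: TEMPO-catalysed oxidation with NaClO2 as terminal oxidant takes the primary alcohol through the aldehyde to the carboxylic acid under buffered conditions that keep hypochlorite low and so avoid chlorination of the methoxyarenes.

Step 10
Reactants: 15 2-[2-(2-ethyl-4,6-dimethoxybenzoyl)-3,5-dimethoxyphenyl]acetic acid; 16 2,2,6-trimethyl-4H-1,3-dioxin-4-one
Product: 18 6-{3-[2-(2-ethyl-4,6-dimethoxybenzoyl)-3,5-dimethoxyphenyl]-2-oxopropyl}-2,2-dimethyl-4H-1,3-dioxin-4-one, via acyl imidazolide 17 (not isolated)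
Conditions: 15, CDI, THF, rt; added to 16 + LiN(SiMe3)2 (3 equiv each), THF, −78 °C; then 1 M HCl
Reagents that add atoms: none
Why: In this vinylogous Claisen acylation the acid, activated as its imidazolide, is attacked by the γ-carbon of the lithium dienolate of the dioxinone, excess dienolate absorbing the acidic protons of product and acyl donor, while the shielded diaryl ketone should not react at −78 °C.

Step 11
Reactants: 18 6-{3-[2-(2-ethyl-4,6-dimethoxybenzoyl)-3,5-dimethoxyphenyl]-2-oxopropyl}-2,2-dimethyl-4H-1,3-dioxin-4-one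
Product: 20 6-{[2-(2-ethyl-4,6-dimethoxybenzoyl)-3,5-dimethoxyphenyl]methyl}-4-hydroxy-2H-pyran-2-one, via acylketene 19 (not isolated)
Conditions: PhMe, 110 °C
Reagents that add atoms: none
Why: Thermal retro-hetero-Diels–Alder loss of acetone from the dioxinone gives an acylketene that is captured by the enol oxygen of the neighbouring ketone in a six-membered lactonisation, forming the 4-hydroxy-2-pyranone under neutral conditions that avoid aldol attack on the diaryl ketone.

Step 12
Reactants: 20 6-{[2-(2-ethyl-4,6-dimethoxybenzoyl)-3,5-dimethoxyphenyl]methyl}-4-hydroxy-2H-pyran-2-one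
Product: 21 6-{[2-(2-ethyl-4,6-dihydroxybenzoyl)-3,5-dihydroxyphenyl]methyl}-4-hydroxy-2H-pyran-2-one
Conditions: BBr3 (10 equiv), CH2Cl2, −78 °C to rt; then H2O
Reagents that add atoms: none
Why: Lewis acid-mediated cleavage of all four aryl methyl ethers with BBr3, the two ortho to the ketone assisted by chelation, should unveil the phenols, since the 4-hydroxy-2-pyranone and the diaryl ketone are stable to these conditions.

Compound list
1 | 2-(3,5-dimethoxyphenyl)acetic acid | COc1cc(CC(=O)O)cc(OC)c1 | starting material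
2 | 2-(3,5-dimethoxyphenyl)ethan-1-ol | COc1cc(CCO)cc(OC)c1 | intermediate
3 | 1-[2-(benzyloxy)ethyl]-3,5-dimethoxybenzene | COc1cc(CCOCc2ccccc2)cc(OC)c1 | intermediate
4 | acetic acid | CC(=O)O | starting material
5 | acetyl trifluoroacetate (acetic trifluoroacetic anhydride) | CC(=O)OC(=O)C(F)(F)F | intermediate (not isolated)
6 | 1-{2-[2-(benzyloxy)ethyl]-4,6-dimethoxyphenyl}ethan-1-one | CC(=O)c1c(OC)cc(OC)cc1CCOCc1ccccc1 | intermediate
7 | ethyl acetate | CCOC(C)=O | starting material
8 | 1-{2-[2-(benzyloxy)ethyl]-4,6-dimethoxyphenyl}butane-1,3-dione | CC(=O)CC(=O)c1c(OC)cc(OC)cc1CCOCc1ccccc1 | intermediate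
9 | ethyl (E)-pent-2-enoate | CC/C=C/C(=O)OCC | starting material
10 | ethyl 4-acetyl-5-{2-[2-(benzyloxy)ethyl]-4,6-dimethoxyphenyl}-3-ethyl-5-oxopentanoate (racemic mixture of diastereomers) | CCOC(=O)CC(CC)C(C(C)=O)C(=O)c1c(OC)cc(OC)cc1CCOCc1ccccc1 | intermediate (not isolated)
11 | rac-(4S,5R)-4-{2-[2-(benzyloxy)ethyl]-4,6-dimethoxybenzoyl}-5-ethylcyclohexane-1,3-dione (trans, racemic, one enantiomer drawn) | CC[C@@H]1CC(=O)CC(=O)[C@H]1C(=O)c1c(OC)cc(OC)cc1CCOCc1ccccc1 | intermediate
12 | {2-[2-(benzyloxy)ethyl]-4,6-dimethoxyphenyl}(2-ethyl-6-hydroxy-4-methoxyphenyl)methanone | CCc1cc(OC)cc(O)c1C(=O)c1c(OC)cc(OC)cc1CCOCc1ccccc1 | intermediate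
13 | {2-[2-(benzyloxy)ethyl]-4,6-dimethoxyphenyl}(2-ethyl-4,6-dimethoxyphenyl)methanone | CCc1cc(OC)cc(OC)c1C(=O)c1c(OC)cc(OC)cc1CCOCc1ccccc1 | intermediate
14 | (2-ethyl-4,6-dimethoxyphenyl)[2-(2-hydroxyethyl)-4,6-dimethoxyphenyl]methanone | CCc1cc(OC)cc(OC)c1C(=O)c1c(OC)cc(OC)cc1CCO | intermediate
15 | 2-[2-(2-ethyl-4,6-dimethoxybenzoyl)-3,5-dimethoxyphenyl]acetic acid | CCc1cc(OC)cc(OC)c1C(=O)c1c(OC)cc(OC)cc1CC(=O)O | intermediate
16 | 2,2,6-trimethyl-4H-1,3-dioxin-4-one | CC1=CC(=O)OC(C)(C)O1 | starting material
17 | 2-[2-(2-ethyl-4,6-dimethoxybenzoyl)-3,5-dimethoxyphenyl]-1-(1H-imidazol-1-yl)ethan-1-one | CCc1cc(OC)cc(OC)c1C(=O)c1c(OC)cc(OC)cc1CC(=O)n1ccnc1 | intermediate (not isolated)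
18 | 6-{3-[2-(2-ethyl-4,6-dimethoxybenzoyl)-3,5-dimethoxyphenyl]-2-oxopropyl}-2,2-dimethyl-4H-1,3-dioxin-4-one | CCc1cc(OC)cc(OC)c1C(=O)c1c(OC)cc(OC)cc1CC(=O)CC1=CC(=O)OC(C)(C)O1 | intermediate
19 | 6-[2-(2-ethyl-4,6-dimethoxybenzoyl)-3,5-dimethoxyphenyl]hex-1-ene-1,3,5-trione (acylketene) | CCc1cc(OC)cc(OC)c1C(=O)c1c(OC)cc(OC)cc1CC(=O)CC(=O)C=C=O | intermediate (not isolated)
20 | 6-{[2-(2-ethyl-4,6-dimethoxybenzoyl)-3,5-dimethoxyphenyl]methyl}-4-hydroxy-2H-pyran-2-one | CCc1cc(OC)cc(OC)c1C(=O)c1c(OC)cc(OC)cc1Cc1cc(O)cc(=O)o1 | intermediate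
21 | 6-{[2-(2-ethyl-4,6-dihydroxybenzoyl)-3,5-dihydroxyphenyl]methyl}-4-hydroxy-2H-pyran-2-one | CCc1cc(O)cc(O)c1C(=O)c1c(O)cc(O)cc1Cc1cc(O)cc(=O)o1 | target

Total step count: 12. Longest linear sequence: 12 steps (1 to 21).

Steps most likely to fail

Step 5. The conjugate addition of the hindered diketone enolate to the β-substituted enoate may be slow, so that ethoxide-induced retro-Claisen deacetylation of 8 or of the open-chain adduct competes with ring closure. The fallback reverses the order of the two bond formations and sets out from 8. The dianion of 8 (LiN(i-Pr)2, 2.2 equiv, THF, −78 °C) should add through its terminal carbon to the carbonyl group of (E)-pent-2-enal to give (E)-1-{2-[2-(benzyloxy)ethyl]-4,6-dimethoxyphenyl}-5-hydroxynon-6-ene-1,3-dione F1. Oxidation of the allylic alcohol (MnO2, CH2Cl2, rt) should give (E)-1-{2-[2-(benzyloxy)ethyl]-4,6-dimethoxyphenyl}non-6-ene-1,3,5-trione F2. Mild base (K2CO3, MeOH, rt) should then induce a 6-endo-trig intramolecular Michael addition of the carbon between the aryl ketone and the neighbouring carbonyl onto the enone. The fallback rejoins the route at 11.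

Step 6. Iodination of the enolised dione may stall at the carbon between the two ring carbonyls without elimination, or enol ether formation may be incomplete, leaving partly oxidised mixtures. The fallback drops the halogen/enol ether pathway for a quinone hydride-abstraction dehydrogenation and sets out from 11. DDQ (1.5 equiv, 1,4-dioxane, reflux) should give {2-[2-(benzyloxy)ethyl]-4,6-dimethoxyphenyl}(2-ethyl-4,6-dihydroxyphenyl)methanone F3. Double O-methylation (MeI, K2CO3, DMF, 50 °C) then rejoins the route at 13.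

Step 10. Proton transfer from the acidic arylacetyl imidazolide to the basic dienolate may outpace C-acylation and return acid 15 on work-up. The fallback makes the same bond under Lewis acid conditions from an aldehyde and sets out from 14. Oxidation with Dess–Martin periodinane (CH2Cl2, rt) should give 2-[2-(2-ethyl-4,6-dimethoxybenzoyl)-3,5-dimethoxyphenyl]acetaldehyde F4. Separately, 16 is converted (LiN(SiMe3)2, Me3SiCl, THF, −78 °C) into [(2,2-dimethyl-4-methylidene-4H-1,3-dioxin-6-yl)oxy]trimethylsilane F5. A vinylogous Mukaiyama aldol addition of this silyl dienol ether to the aldehyde (BF3·OEt2, CH2Cl2, −78 °C) should give racemic 6-{3-[2-(2-ethyl-4,6-dimethoxybenzoyl)-3,5-dimethoxyphenyl]-2-hydroxypropyl}-2,2-dimethyl-4H-1,3-dioxin-4-one F6. A second Dess–Martin oxidation rejoins the route at 18.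

Further compounds
F1 | step 5 | (E)-1-{2-[2-(benzyloxy)ethyl]-4,6-dimethoxyphenyl}-5-hydroxynon-6-ene-1,3-dione (racemic) | CC/C=C/C(O)CC(=O)CC(=O)c1c(OC)cc(OC)cc1CCOCc1ccccc1
F2 | step 5 | (E)-1-{2-[2-(benzyloxy)ethyl]-4,6-dimethoxyphenyl}non-6-ene-1,3,5-trione | CC/C=C/C(=O)CC(=O)CC(=O)c1c(OC)cc(OC)cc1CCOCc1ccccc1
F3 | step 6 | {2-[2-(benzyloxy)ethyl]-4,6-dimethoxyphenyl}(2-ethyl-4,6-dihydroxyphenyl)methanone | CCc1cc(O)cc(O)c1C(=O)c1c(OC)cc(OC)cc1CCOCc1ccccc1
F4 | step 10 | 2-[2-(2-ethyl-4,6-dimethoxybenzoyl)-3,5-dimethoxyphenyl]acetaldehyde | CCc1cc(OC)cc(OC)c1C(=O)c1c(OC)cc(OC)cc1CC=O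
F5 | step 10 | [(2,2-dimethyl-4-methylidene-4H-1,3-dioxin-6-yl)oxy]trimethylsilane | C=C1C=C(O[Si](C)(C)C)OC(C)(C)O1
F6 | step 10 | 6-{3-[2-(2-ethyl-4,6-dimethoxybenzoyl)-3,5-dimethoxyphenyl]-2-hydroxypropyl}-2,2-dimethyl-4H-1,3-dioxin-4-one (racemic) | CCc1cc(OC)cc(OC)c1C(=O)c1c(OC)cc(OC)cc1CC(O)CC1=CC(=O)OC(C)(C)O1
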